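5 questions stand on 4 set-ups, each charged with 0.80 M substrate.

- the set-up with the highest amount of product at the outlet or at the end, in percent of the substrate put in ("none" if the first two lie within 2 percentage points) (oak / larch / cedar / elm / none)
- amount of product at the outlet or at the end, in percent of the substrate put in, oak
- amount of product at the outlet or at the end, in percent of the substrate put in, larch
- amount of product at the outlet or at the end, in percent of the substrate put in, cedar
- amount of product at the outlet or at the end, in percent of the substrate put in, elm

| flask | substrate | remark | time |
|---|---|---|---|
| Saturday's | 0.80 M | run made earlier |  |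
| Tuesday's | 1.1 M | run made earlier |  |
| Friday's | 1.8 M | run made earlier |  |
| oak | 0.80 M | a tube with plug flow, the mixed feed as stated, residence time 2.5 min | 2.5 min |
| larch | 0.80 M | a single well-mixed tank run continuously and read at steady state, 2.5 min in it on average |  |
| cedar | 0.80 M | one stirred flow tank at steady state, fed with the mixture as stated, mean residence time 25.0 min |  |
| elm | 0.80 M | everything together in a closed stirred flask, run for 2.5 min | 2.5 min |

- Saturday's (time / min: product / %, substrate / %): 0.667: 8.8, 37.2; 1.33: 13.3, 15.4; 2.00: 14.5, 10.3; 2.50: 16.9, 7.9
- Tuesday's (time / min: product / %, substrate / %): 0.417: 6.7, 52.8; 1.00: 12.4, 22.5; 2.00: 14.8, 10.2; 3.00: 17.4, 6.4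
- Friday's (time / min: product / %, substrate / %): 0.417: 7.5, 51.0; 1.00: 11.9, 24.7; 2.00: 14.8, 10.6; 3.00: 18.1, 8.1

(readings scatter by 1 percentage point)

- the stated concentrations are those of everything mixed, before any reaction; amounts are the same in each set-up
- on the list of suspects stand: substrate -> product; intermediate A <-> intermediate B; intermediate A -> product; substrate <-> intermediate A
- the earlier runs were made in a closed, stirred flask

The closed-flask curves overlay: at 2.00 min, product reads 14.5% from 0.80 M and 14.8% from 1.8 M, so the steps are treated as first order.

The time scales form a ladder. On the first rung, Saturday's first reading gives substrate an apparent decay constant λ of 1.48 min⁻¹, a time of 0.675 min. By 2.00 min, Tuesday's substrate reads 10.2%, and substrate and intermediate A are taken as a pool in pre-equilibrium.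

On the last rung, Tuesday's and Friday's product readings from 2.00 min to 3.00 min give 0.0352 min⁻¹ as the drain constant κ, the first-order constant with which the pool passes into product. The scatter allows 0.0117 min⁻¹ either way. The drain time 28.4 min is far longer than the first rung. Integrating the drain back to zero time leaves a burst b of 8.58%.

With first-order steps, a tank averages this closed-flask curve over exponentially distributed ages with mean τ, so the outlet product P is b + (1 − b)·κτ/(1 + κτ), less b/(1 + λτ) for the youngest ages. This reckoning, distinct from the forecast, gives 14.2% for larch and 51.2% for cedar, and the scatter of κ alone spreads cedar over a band from 42.2% to 57.7%. Oak and elm share one contact time, and Saturday's reading there is 16.9%.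

The forecast names cedar, with 16.6% for oak, 14.6% for larch, 36% for cedar and 16.6% for elm, saying “long residence lets the reservoir feed back”. Its cedar value lies below this band.

The flask gives cedar as best: 17.3% for oak, 17.3% for elm, 15.0% for larch and 46.6% for cedar.

    substrate → product (k = 0.00360 s⁻¹)
    intermediate A ⇌ intermediate B (K = 0.290, k = 0.00330 s⁻¹)
    intermediate A → product (k = 2.60 × 10⁻⁴ s⁻¹)
    substrate ⇌ intermediate A (K = 9.00, k = 0.0230 s⁻¹)

Substrate's forward half-life into intermediate A, 0.50 min, is shorter than its 3.2 min into product. Cedar's mean residence time is 0.881 of the drain time and larch's 0.0881, and the two outlets differ by 32 percentage points. Cedar's 46.6% lies inside the band, above 42.2% and below 57.7%. On larch, the same drain constant gave 14.2%, and the tank delivers 15.0%.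

The numbers in the tables were generated by integration from invented constants; the scatter is artificial.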